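The dihydrofuran ring (O1, C2, C3, C3a, C7a) is disconnected at O1–C2 and C2–C3 into an ortho-quinone methide of the benzo ring (C7a=O1, C3a=C3 bearing the dimethoxyphenyl group) and a one-carbon benzylidene unit, a chiral sulfonium ylide carrying C2 and its trioxygenated aryl group. The key step exploits the phenolic O1 on C7a ortho to the benzylic C3 and the electron-rich benzylic C2: formal (4+1) annulation forms C2–C3 and then closes the ring by attack of O1 on C2 with loss of the sulfide, setting both stereocentres trans. The precursor is a 2-(α-sulfonylbenzyl)phenol plus an isothiocineole-derived benzylsulfonium salt. Ether exchange and a late Heck reaction add the stilbene arm.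

Key step: step 6

Assumption: the sense of induction of the sulfonium ylide is taken from the accepted conformational model for this sulfide (given in step 6), which places the (1R,4R,5R)-sulfide in the 2S series; if a test reaction showed the opposite sense, the enantiomeric sulfide would be used with no other change.

Step 1
Reactants: 1 5-bromo-1,2,3-trimethoxybenzene
Product: 2 bromoaldehyde (6-bromo-2,3,4-trimethoxybenzaldehyde)
Conditions: Cl2CHOMe, TiCl4, CH2Cl2, 0 °C to rt; then H2O
Reagents that add atoms: dichloromethyl methyl ether, COC(Cl)Cl; water, O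
Why: Rieche formylation (electrophilic aromatic substitution) can only enter at the two symmetry-equivalent free positions, ortho to bromine and para to a methoxy group, so a single aldehyde should result after hydrolysis.

Step 2
Reactants: 2 bromoaldehyde (6-bromo-2,3,4-trimethoxybenzaldehyde)
Product: 3 salicylaldehyde (6-bromo-2-hydroxy-3,4-dimethoxybenzaldehyde)
Conditions: BCl3 (1.2 equiv), CH2Cl2, −78 to 0 °C; then H2O
Reagents that add atoms: none
Why: Chelation-directed Lewis-acid ether cleavage, in which BCl3 bound to the aldehyde oxygen cleaves only the ortho methoxy group through a six-membered boron chelate, should leave the other two methyl ethers and the aryl bromide untouched.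

Step 3
Reactants: 3 salicylaldehyde (6-bromo-2-hydroxy-3,4-dimethoxybenzaldehyde); 4 3,5-dimethoxyphenylmagnesium chloride (2.5 equiv)
Product: 5 benzhydrol (racemic 3-bromo-2-[(3,5-dimethoxyphenyl)(hydroxy)methyl]-5,6-dimethoxyphenol)
Conditions: THF, −78 to 0 °C; then aq. NH4Cl
Reagents that add atoms: none
Why: Grignard 1,2-addition to the aldehyde of the magnesium phenoxide (the first equivalent is consumed by the phenol) should give the racemic ortho-hydroxybenzhydrol, whose configuration is irrelevant because this carbon becomes trigonal in step 6.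

Step 4
Reactants: 5 benzhydrol (racemic 3-bromo-2-[(3,5-dimethoxyphenyl)(hydroxy)methyl]-5,6-dimethoxyphenol)
Product: 6 sulfone (racemic 3-bromo-2-[(3,5-dimethoxyphenyl)(4-methylbenzenesulfonyl)methyl]-5,6-dimethoxyphenol)
Conditions: TolSO2Na (3 equiv), HCO2H, CH2Cl2/H2O, rt
Reagents that add atoms: sodium 4-methylbenzenesulfinate, Cc1ccc(cc1)S(=O)[O-].[Na+]
Why: Acid-promoted SN1 substitution through the benzhydryl cation stabilised by the ortho hydroxy and para methoxy groups, trapped at sulfur by the soft sulfinate, should give the sulfone that serves as a base-triggered ortho-quinone methide precursor.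

Step 5
Reactants: 7 (1R,4R,5R)-isothiocineole; 8 3,4,5-trimethoxybenzyl bromide
Product: 9 sulfonium triflate ((1R,4R,5R,6R)-4,7,7-trimethyl-6-[(3,4,5-trimethoxyphenyl)methyl]-6-thiabicyclo[3.2.1]octan-6-ium trifluoromethanesulfonate)
Conditions: LiOTf, CH2Cl2/H2O, rt
Reagents that add atoms: lithium trifluoromethanesulfonate, [Li+].[O-]S(=O)(=O)C(F)(F)F
Why: SN2 S-alkylation of the sulfide by the benzylic bromide with exchange to the non-nucleophilic triflate should occur on the less hindered exo lone pair of sulfur and so give one sulfonium diastereomer.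

Step 6
Reactants: 6 sulfone (racemic 3-bromo-2-[(3,5-dimethoxyphenyl)(4-methylbenzenesulfonyl)methyl]-5,6-dimethoxyphenol); 9 sulfonium triflate (1.2 equiv)
Product: 13 bromodihydrobenzofuran ((2S,3S)-4-bromo-3-(3,5-dimethoxyphenyl)-6,7-dimethoxy-2-(3,4,5-trimethoxyphenyl)-2,3-dihydro-1-benzofuran), via ortho-quinone methide 10 (not isolated), via sulfonium ylide 11 (not isolated), via sulfonium phenoxide zwitterion 12 (not isolated)
Conditions: Cs2CO3 (3 equiv), 4 Å molecular sieves, MeCN/CH2Cl2, −20 °C to rt
Reagents that add atoms: none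
Why: Cs2CO3 turns 6 into ortho-quinone methide 10 by loss of sulfinate and deprotonates 9 to the semi-stabilised ylide 11; the ylide carbon adds to the methide carbon C3 of 10 with rearomatisation of the benzo ring to give zwitterion 12, in which the phenoxide O1 displaces the sulfide from C2. The closest known reaction type is the formal (4+1) annulation of in situ generated ortho-quinone methides with sulfur ylides to trans-2,3-dihydrobenzofurans, here run with a chiral sulfonium benzylide of the kind used in asymmetric epoxidation and aziridination. The dihydrofuran ring closes through the O1–C2 bond in a 5-exo-tet SN2 displacement with inversion at C2. C2 is controlled by the sulfide (aryl group syn to the sulfur lone pair in the ylide, approach of 10 to the face remote from the gem-dimethyl carbon, then inversion, giving 2S), and C3 by the open transition state of C–C bond formation that keeps the two aryl groups anti, the betaine so formed being the one whose reactive conformer (sulfonium anti to C3a) closes to the trans ring. The step needs attack at C3 instead of O-benzylation of the phenoxide, trans over cis closure, and ring closure faster than elimination of the sulfide toward the triarylethene. The gain of aromaticity on C3 attack, the steric bias of the bicyclic sulfide and the favourable five-membered closure at low temperature should secure these, and the sulfide is recovered.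

Step 7
Reactants: 13 bromodihydrobenzofuran ((2S,3S)-4-bromo-3-(3,5-dimethoxyphenyl)-6,7-dimethoxy-2-(3,4,5-trimethoxyphenyl)-2,3-dihydro-1-benzofuran)
Product: 14 heptaphenol ((2S,3S)-4-bromo-3-(3,5-dihydroxyphenyl)-2-(3,4,5-trihydroxyphenyl)-2,3-dihydro-1-benzofuran-6,7-diol)
Conditions: BBr3 (excess), CH2Cl2, −78 to 0 °C; cold pH 7 buffer work-up under argon, EtOAc extraction, crude solid used directly
Reagents that add atoms: none
Why: Lewis-acid cleavage of the seven aryl methyl ethers (BBr3 demethylation) is done while no alkene is present and should spare the benzylic C2–O1 bond, because boron bound to the methoxy oxygens (the central one of the trimethoxyphenyl ring reacting first) makes the C2 aryl group electron-poor.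

Step 8
Reactants: 14 heptaphenol ((2S,3S)-4-bromo-3-(3,5-dihydroxyphenyl)-2-(3,4,5-trihydroxyphenyl)-2,3-dihydro-1-benzofuran-6,7-diol)
Product: 16 heptasilyl ether (heptakis-O-(tert-butyldimethylsilyl) derivative of 14), via hexasilyl ether 15 (not isolated)
Conditions: TBSCl (6.5 equiv), imidazole, DMF/CH2Cl2, rt, argon; then TBSOTf (1.5 equiv), 2,6-lutidine, 0 °C
Reagents that add atoms: tert-butyldimethylsilyl chloride, CC(C)(C)[Si](C)(C)Cl; tert-butyldimethylsilyl trifluoromethanesulfonate, CC(C)(C)[Si](C)(C)OS(=O)(=O)C(F)(F)F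
Why: Imidazole-mediated O-silylation should cap the six less hindered phenols first, the C4' hydroxyl flanked by two silyloxy groups reacting last, and the more electrophilic silyl triflate with 2,6-lutidine then completes the persilylation to ethers removable without acid, leaving the bromide and both stereocentres untouched.

Step 9
Reactants: 17 3,5-dihydroxybenzaldehyde
Product: 18 silylated aldehyde (3,5-bis(tert-butyldimethylsilyloxy)benzaldehyde)
Conditions: TBSCl, imidazole, DMF, rt
Reagents that add atoms: tert-butyldimethylsilyl chloride, CC(C)(C)[Si](C)(C)Cl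
Why: Imidazole-mediated silylation of both phenols is standard and leaves the aldehyde untouched.

Step 10
Reactants: 18 silylated aldehyde (3,5-bis(tert-butyldimethylsilyloxy)benzaldehyde)
Product: 19 styrene (1-ethenyl-3,5-bis(tert-butyldimethylsilyloxy)benzene)
Conditions: Ph3PCH3Br (slight excess), n-BuLi, THF, 0 °C; then 18, 0 °C to rt
Reagents that add atoms: methyltriphenylphosphonium bromide, C[P+](c1ccccc1)(c1ccccc1)c1ccccc1.[Br-]
Why: Wittig methylenation with the pre-formed non-stabilised ylide should convert the aldehyde to the styrene without touching the aryl silyl ethers.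

Step 11
Reactants: 16 heptasilyl ether (aryl bromide); 19 styrene (1-ethenyl-3,5-bis(tert-butyldimethylsilyloxy)benzene)
Product: 20 nonasilyl ether (nonakis-O-(tert-butyldimethylsilyl) derivative of 21 with the (E)-alkene in place)
Conditions: Pd2(dba)3 (2.5 mol %), P(t-Bu)3·HBF4 (10 mol %), Cy2NMe, 1,4-dioxane, 80 °C
Reagents that add atoms: none
Why: Mizoroki–Heck reaction (oxidative addition of the hindered electron-rich aryl bromide to the zerovalent palladium–P(t-Bu)3 catalyst, syn insertion at the terminal alkene carbon, syn β-hydride elimination) should give the (E)-stilbene under amine-base conditions that leave silyl ethers and both stereocentres untouched.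

Step 12
Reactants: 20 nonasilyl ether (nonakis-O-(tert-butyldimethylsilyl) derivative of 21)
Product: 21 Scirpusin C ((2S,3S)-3-(3,5-dihydroxyphenyl)-4-[(E)-2-(3,5-dihydroxyphenyl)ethenyl]-2-(3,4,5-trihydroxyphenyl)-2,3-dihydro-1-benzofuran-6,7-diol)
Conditions: TBAF/AcOH (1:1, excess), THF, 0 °C, argon
Reagents that add atoms: none
Why: Fluoride-induced cleavage of the nine aryl silyl ethers, buffered with acetic acid to stay near neutral, should avoid both acid-induced ionisation or Friedel–Crafts chemistry of the stilbene–dihydrobenzofuran and phenoxide-induced quinone-methide ring opening or autoxidation.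

Compound list
1 | 5-bromo-1,2,3-trimethoxybenzene | COc1cc(Br)cc(OC)c1OC | starting material
2 | 6-bromo-2,3,4-trimethoxybenzaldehyde | COc1cc(Br)c(C=O)c(OC)c1OC | intermediate
3 | 6-bromo-2-hydroxy-3,4-dimethoxybenzaldehyde | COc1cc(Br)c(C=O)c(O)c1OC | intermediate
4 | 3,5-dimethoxyphenylmagnesium chloride (commercial THF solution) | COc1cc(OC)cc([Mg]Cl)c1 | starting material
5 | 3-bromo-2-[(3,5-dimethoxyphenyl)(hydroxy)methyl]-5,6-dimethoxyphenol (racemic) | COc1cc(Br)c(C(O)c2cc(OC)cc(OC)c2)c(O)c1OC | intermediate
6 | 3-bromo-2-[(3,5-dimethoxyphenyl)(4-methylbenzenesulfonyl)methyl]-5,6-dimethoxyphenol (racemic) | COc1cc(Br)c(C(c2cc(OC)cc(OC)c2)S(=O)(=O)c2ccc(C)cc2)c(O)c1OC | intermediate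
7 | (1R,4R,5R)-4,7,7-trimethyl-6-thiabicyclo[3.2.1]octane (isothiocineole, commercial) | C[C@@H]1CC[C@@H]2C[C@H]1SC2(C)C | starting material
8 | 5-(bromomethyl)-1,2,3-trimethoxybenzene (3,4,5-trimethoxybenzyl bromide) | COc1cc(CBr)cc(OC)c1OC | starting material
9 | (1R,4R,5R,6R)-4,7,7-trimethyl-6-[(3,4,5-trimethoxyphenyl)methyl]-6-thiabicyclo[3.2.1]octan-6-ium trifluoromethanesulfonate | C[C@@H]1CC[C@@H]2C[C@H]1[S@@+](Cc1cc(OC)c(OC)c(OC)c1)C2(C)C.[O-]S(=O)(=O)C(F)(F)F | intermediate
10 | 5-bromo-6-[(3,5-dimethoxyphenyl)methylidene]-2,3-dimethoxycyclohexa-2,4-dien-1-one (ortho-quinone methide, alkene geometry not defined, formed in situ) | COC1=C(OC)C(=O)C(=Cc2cc(OC)cc(OC)c2)C(Br)=C1 | intermediate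
11 | sulfonium ylide of 9 (benzylic carbanion on sulfur, formed in situ) | C[C@@H]1CC[C@@H]2C[C@H]1[S@@+]([CH-]c1cc(OC)c(OC)c(OC)c1)C2(C)C | intermediate
12 | phenoxide–sulfonium zwitterion from attack of 11 on C3 of 10 (C3 as in 13, C2 bearing the sulfonium group that O1 displaces with inversion, formed in situ) | COc1cc(Br)c(c([O-])c1OC)[C@H](c1cc(OC)cc(OC)c1)[C@H](c1cc(OC)c(OC)c(OC)c1)[S@+]4C(C)(C)[C@@H]5CC[C@@H](C)[C@H]4C5 | intermediate
13 | (2S,3S)-4-bromo-3-(3,5-dimethoxyphenyl)-6,7-dimethoxy-2-(3,4,5-trimethoxyphenyl)-2,3-dihydro-1-benzofuran | Brc1cc(OC)c(OC)c2c1[C@H](c1cc(OC)cc(OC)c1)[C@@H](c1cc(OC)c(OC)c(OC)c1)O2 | intermediate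
14 | (2S,3S)-4-bromo-3-(3,5-dihydroxyphenyl)-2-(3,4,5-trihydroxyphenyl)-2,3-dihydro-1-benzofuran-6,7-diol | Brc1cc(O)c(O)c2c1[C@H](c1cc(O)cc(O)c1)[C@@H](c1cc(O)c(O)c(O)c1)O2 | intermediate
15 | 4-[(2S,3S)-4-bromo-3-[3,5-bis(tert-butyldimethylsilyloxy)phenyl]-6,7-bis(tert-butyldimethylsilyloxy)-2,3-dihydro-1-benzofuran-2-yl]-2,6-bis(tert-butyldimethylsilyloxy)phenol (hexasilyl ether with the C4' hydroxyl free, formed in situ) | Brc1cc(O[Si](C)(C)C(C)(C)C)c(O[Si](C)(C)C(C)(C)C)c2c1[C@H](c1cc(O[Si](C)(C)C(C)(C)C)cc(O[Si](C)(C)C(C)(C)C)c1)[C@@H](c1cc(O[Si](C)(C)C(C)(C)C)c(O)c(O[Si](C)(C)C(C)(C)C)c1)O2 | intermediate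
16 | heptakis-O-(tert-butyldimethylsilyl) derivative of 14, (2S,3S) | Brc1cc(O[Si](C)(C)C(C)(C)C)c(O[Si](C)(C)C(C)(C)C)c2c1[C@H](c1cc(O[Si](C)(C)C(C)(C)C)cc(O[Si](C)(C)C(C)(C)C)c1)[C@@H](c1cc(O[Si](C)(C)C(C)(C)C)c(O[Si](C)(C)C(C)(C)C)c(O[Si](C)(C)C(C)(C)C)c1)O2 | intermediate
17 | 3,5-dihydroxybenzaldehyde | O=Cc1cc(O)cc(O)c1 | starting material
18 | 3,5-bis(tert-butyldimethylsilyloxy)benzaldehyde | O=Cc1cc(O[Si](C)(C)C(C)(C)C)cc(O[Si](C)(C)C(C)(C)C)c1 | intermediate
19 | 1-ethenyl-3,5-bis(tert-butyldimethylsilyloxy)benzene | C=Cc1cc(O[Si](C)(C)C(C)(C)C)cc(O[Si](C)(C)C(C)(C)C)c1 | intermediate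
20 | nonakis-O-(tert-butyldimethylsilyl) derivative of 21, (2S,3S,E) | CC(C)(C)[Si](C)(C)Oc1cc(O[Si](C)(C)C(C)(C)C)cc(/C=C/c2cc(O[Si](C)(C)C(C)(C)C)c(O[Si](C)(C)C(C)(C)C)c3c2[C@H](c2cc(O[Si](C)(C)C(C)(C)C)cc(O[Si](C)(C)C(C)(C)C)c2)[C@@H](c2cc(O[Si](C)(C)C(C)(C)C)c(O[Si](C)(C)C(C)(C)C)c(O[Si](C)(C)C(C)(C)C)c2)O3)c1 | intermediate
21 | Scirpusin C, (2S,3S)-3-(3,5-dihydroxyphenyl)-4-[(E)-2-(3,5-dihydroxyphenyl)ethenyl]-2-(3,4,5-trihydroxyphenyl)-2,3-dihydro-1-benzofuran-6,7-diol | Oc1cc(O)cc(/C=C/c2cc(O)c(O)c3c2[C@H](c2cc(O)cc(O)c2)[C@@H](c2cc(O)c(O)c(O)c2)O3)c1 | target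

Total step count: 12. Longest linear sequence: 9 (steps 1, 2, 3, 4, 6, 7, 8, 11, 12).

Steps most likely to fail

Step 6. The ylide may add to the quinone methide with poor facial or trans/cis discrimination, the crowded methide carbon may react sluggishly, or zwitterion 12 may lose the sulfide by elimination toward the triarylethene instead of closing. The fallback sets out from 6 and returns at 13, building C2–C3 and O1–C2 in separate events. Sulfone 6 is treated with Cs2CO3, 3,4,5-trimethoxybenzaldehyde and a thiazolium-derived N-heterocyclic carbene (from 3-benzyl-5-(2-hydroxyethyl)-4-methylthiazolium chloride); Stetter-type acyl-anion addition to the ortho-quinone methide should give the configurationally labile ketone 2-(2-bromo-6-hydroxy-4,5-dimethoxyphenyl)-2-(3,5-dimethoxyphenyl)-1-(3,4,5-trimethoxyphenyl)ethan-1-one F1. Noyori-type asymmetric transfer hydrogenation with dynamic kinetic resolution (RuCl(TsDPEN)(p-cymene), enantiomer chosen to give the 2S diaryl carbon, HCO2H/Et3N) then sets that carbon and gives (1R,2S)-2-(2-bromo-6-hydroxy-4,5-dimethoxyphenyl)-2-(3,5-dimethoxyphenyl)-1-(3,4,5-trimethoxyphenyl)ethan-1-ol F2. Acid-catalysed cyclisation (camphorsulfonic acid, CH2Cl2, 0 °C) through the benzylic cation closes the O1–C2 bond; the trans isomer is the thermodynamic product and the diaryl carbon is not touched, which gives 13.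

Step 11. Oxidative addition at the bromide flanked by the C3 substituent may be slow, with competing protodebromination or loss of silyl groups at the temperature needed. The fallback sets out from 16 and returns at 20, splitting the bond formation into a less demanding vinyl transfer and an alkene metathesis. Stille coupling of 16 with tributyl(vinyl)stannane (Pd[P(t-Bu)3]2, toluene, 80 °C, neutral conditions) should give the 4-ethenyl heptasilyl ether F3; cross-metathesis of F3 with an excess of 19 (second-generation Hoveyda–Grubbs catalyst, CH2Cl2, 40 °C) should then give the (E)-stilbene 20.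

Step 12. The free nonaphenol may degrade in the presence of fluoride and tetrabutylammonium salts, or during their chromatographic removal, by autoxidation of pyrogallol and catechol phenoxides or by quinone-methide opening of the dihydrofuran ring. The fallback sets out from 20 and returns at 21, exchanging the protecting group before the final unmasking. Desilylative acetylation in one flask (TBAF, Ac2O, THF, 0 °C) traps each phenoxide as it forms and should give the stable, purifiable nonaacetate of Scirpusin C F4. Neutral transesterification of F4 (NH4OAc, MeOH/H2O, rt, argon) then releases 21 with only volatile by-products.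

Further compounds
F1 | step 6 | 2-(2-bromo-6-hydroxy-4,5-dimethoxyphenyl)-2-(3,5-dimethoxyphenyl)-1-(3,4,5-trimethoxyphenyl)ethan-1-one (racemic, labile α-carbon) | COc1cc(Br)c(c(O)c1OC)C(C(=O)c1cc(OC)c(OC)c(OC)c1)c1cc(OC)cc(OC)c1
F2 | step 6 | (1R,2S)-2-(2-bromo-6-hydroxy-4,5-dimethoxyphenyl)-2-(3,5-dimethoxyphenyl)-1-(3,4,5-trimethoxyphenyl)ethan-1-ol | COc1cc(Br)c(c(O)c1OC)[C@H](c1cc(OC)cc(OC)c1)[C@@H](O)c1cc(OC)c(OC)c(OC)c1
F3 | step 11 | heptakis-O-(tert-butyldimethylsilyl) derivative of (2S,3S)-3-(3,5-dihydroxyphenyl)-4-ethenyl-2-(3,4,5-trihydroxyphenyl)-2,3-dihydro-1-benzofuran-6,7-diol | C=Cc1cc(O[Si](C)(C)C(C)(C)C)c(O[Si](C)(C)C(C)(C)C)c2c1[C@H](c1cc(O[Si](C)(C)C(C)(C)C)cc(O[Si](C)(C)C(C)(C)C)c1)[C@@H](c1cc(O[Si](C)(C)C(C)(C)C)c(O[Si](C)(C)C(C)(C)C)c(O[Si](C)(C)C(C)(C)C)c1)O2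
F4 | step 12 | nona-O-acetyl derivative of Scirpusin C, (2S,3S,E) | CC(=O)Oc1cc(OC(C)=O)cc(/C=C/c2cc(OC(C)=O)c(OC(C)=O)c3c2[C@H](c2cc(OC(C)=O)cc(OC(C)=O)c2)[C@@H](c2cc(OC(C)=O)c(OC(C)=O)c(OC(C)=O)c2)O3)c1
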